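Postlupulone is disconnected at the three side-chain C2'=C3' double bonds of its 3-methylbut-2-enyl groups, one on the enol carbon C4 and two on the quaternary C6 of the single cyclohexadienone ring. Because all three chains end in the same trisubstituted alkene, one ruthenium-catalysed cross-metathesis with 2-methylbut-2-ene can exchange three terminal vinyl ends for isopropylidene ends at once, without forming any ring or stereocentre. The precursor is the fully assembled 2-propanoyl-3,5-dihydroxycyclohexadienone core carrying plain allyl groups at C4 and twice at C6, made in one dearomatising palladium-catalysed triallylation of commercial 2,4,6-trihydroxypropiophenone with allyl alcohol.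

Key step: step 2

Assumption: the dearomatised compounds are drawn as the 3,5-dihydroxy-2,4-dien-1-one enol tautomer; they are rapidly equilibrating enol forms of one β-tricarbonyl system, and the acidic enol is left unprotected because ruthenium alkylidenes tolerate it and protection would add steps.

Step 1
Reactants: 1 2,4,6-trihydroxypropiophenone (1-(2,4,6-trihydroxyphenyl)propan-1-one); 2 allyl alcohol (prop-2-en-1-ol)
Product: 5 3,5-dihydroxy-2-propanoyl-4,6,6-tri(prop-2-enyl)cyclohexa-2,4-dien-1-one, via monoallyl acylphloroglucinol 3 (not isolated), via diallyl acylphloroglucinol 4 (not isolated)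
Conditions: allyl alcohol (3.1 equiv), Pd(PPh3)4 (5 mol %), Et3B (30 mol %), degassed THF, 50 °C, argon; aq. NH4Cl work-up, chromatography
Reagents that add atoms: allyl alcohol, C=CCO
Why: Threefold dearomative Tsuji–Trost allylation, in which zerovalent palladium ionises the borane-activated allyl alcohol to a π-allylpalladium cation that the phloroglucinol enol carbons capture, first at the two free ring CH positions (3, then 4) and then at one allyl-bearing carbon, which creates the quaternary C6 and leaves the ring as the enolised dienone 5, while O-allyl ethers are re-ionised by the catalyst so that the groups collect on carbon, and the limited charge of alcohol together with the lower nucleophilicity of the hindered, acidic product should hold the count at three; no stereocentre is formed.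

Step 2
Reactants: 5 3,5-dihydroxy-2-propanoyl-4,6,6-tri(prop-2-enyl)cyclohexa-2,4-dien-1-one; 6 2-methylbut-2-ene
Product: 11 postlupulone (3,5-dihydroxy-4,6,6-tris(3-methylbut-2-enyl)-2-propanoylcyclohexa-2,4-dien-1-one), via C4-monoprenyl dienone 7 (not isolated), via C6-monoprenyl dienone 8 (not isolated), via C4,C6-diprenyl dienone 9 (not isolated), via C6,C6-diprenyl dienone 10 (not isolated)
Conditions: second-generation Grubbs catalyst RuCl2(=CHPh)(PCy3)(H2IMes) (2 × 5 mol %), neat degassed 2-methylbut-2-ene (ca. 0.02 M in 5), sealed tube, 40 °C, argon; then DMSO, silica filtration, chromatography and storage under argon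
Reagents that add atoms: 2-methylbut-2-ene, CC=C(C)C
Why: The benzylidene precatalyst exchanges with the solvent olefin to give ruthenium isopropylidene (and ethylidene) carbenes, each terminal CH=CH2 of 5 adds to the carbene to form a ruthenacyclobutane, and cycloreversion releases the chain as CH2-CH=C(CH3)2 while the resulting ruthenium methylidene is recharged by 2-methylbut-2-ene with loss of propene (Chauvin cycle). This is olefin cross-metathesis of a monosubstituted with a trisubstituted alkene, the allyl-to-prenyl exchange that is well established on allylated acylphloroglucinol and related enolised polyketone cores. No ring is closed and no stereocentre is created: C6 ends with two identical chains (the C6 stereocentre of 8 and 9 is transient) and each new alkene bears two identical methyl groups, so no E/Z isomers exist. The selectivity needed is threefold cross-metathesis over ring-closing metathesis of the geminal allyl pair on C6 (a spiro-fused cyclopentene) and over homodimerisation; it is secured mainly by the solvent-level excess of 2-methylbut-2-ene, which keeps the resting carbenes solvent-derived and intercepts any substrate-bound carbene, while in the substrate the unhindered monosubstituted termini react fast and the tetrasubstituted ring enol alkenes do not react at all. But-2-enyl chains that arise from ethylidene transfer are disubstituted and are processed further, whereas the trisubstituted prenyl alkenes do not re-enter the cycle, so the mixture should funnel to 11.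

Compound list
1 | 2,4,6-trihydroxypropiophenone (1-(2,4,6-trihydroxyphenyl)propan-1-one) | CCC(=O)c1c(O)cc(O)cc1O | starting material
2 | allyl alcohol (prop-2-en-1-ol) | C=CCO | starting material
3 | 1-[2,4,6-trihydroxy-3-(prop-2-enyl)phenyl]propan-1-one (formed in the flask, not isolated) | CCC(=O)c1c(O)cc(O)c(CC=C)c1O | intermediate
4 | 1-[2,4,6-trihydroxy-3,5-di(prop-2-enyl)phenyl]propan-1-one (formed in the flask, not isolated) | CCC(=O)c1c(O)c(CC=C)c(O)c(CC=C)c1O | intermediate
5 | 3,5-dihydroxy-2-propanoyl-4,6,6-tri(prop-2-enyl)cyclohexa-2,4-dien-1-one (achiral) | CCC(=O)C1=C(O)C(CC=C)=C(O)C(CC=C)(CC=C)C1=O | intermediate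
6 | 2-methylbut-2-ene | CC=C(C)C | starting material
7 | 3,5-dihydroxy-4-(3-methylbut-2-enyl)-2-propanoyl-6,6-di(prop-2-enyl)cyclohexa-2,4-dien-1-one (achiral, not isolated) | CCC(=O)C1=C(O)C(CC=C(C)C)=C(O)C(CC=C)(CC=C)C1=O | intermediate
8 | 3,5-dihydroxy-6-(3-methylbut-2-enyl)-2-propanoyl-4,6-di(prop-2-enyl)cyclohexa-2,4-dien-1-one (racemic at C6, not isolated) | CCC(=O)C1=C(O)C(CC=C)=C(O)C(CC=C)(CC=C(C)C)C1=O | intermediate
9 | 3,5-dihydroxy-4,6-bis(3-methylbut-2-enyl)-2-propanoyl-6-(prop-2-enyl)cyclohexa-2,4-dien-1-one (racemic at C6, not isolated) | CCC(=O)C1=C(O)C(CC=C(C)C)=C(O)C(CC=C)(CC=C(C)C)C1=O | intermediate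
10 | 3,5-dihydroxy-6,6-bis(3-methylbut-2-enyl)-2-propanoyl-4-(prop-2-enyl)cyclohexa-2,4-dien-1-one (achiral, not isolated) | CCC(=O)C1=C(O)C(CC=C)=C(O)C(CC=C(C)C)(CC=C(C)C)C1=O | intermediate
11 | postlupulone, 3,5-dihydroxy-4,6,6-tris(3-methylbut-2-enyl)-2-propanoylcyclohexa-2,4-dien-1-one (achiral) | CCC(=O)C1=C(O)C(CC=C(C)C)=C(O)C(CC=C(C)C)(CC=C(C)C)C1=O | target

Total step count: 2
Longest linear sequence: 2 steps

Steps most likely to fail (the route has only two steps, so both are ranked and there is no third to list):

1. Step 2. The threefold exchange may stall at partly exchanged or but-2-enyl chains, the geminal allyl pair on C6 may ring-close once a substrate-bound carbene forms, the acidic β-tricarbonyl enol may bind and deactivate ruthenium, and the electron-rich product may oxidise in air during removal of the metal. Fallback: give up the metathesis and introduce the three prenyl groups as such by anionic C-alkylation, a reaction type that is well established for acylphloroglucinols. It sets out from 1: 1-bromo-3-methylbut-2-ene (2 equiv) in aqueous KOH at 0 °C should alkylate the two free ring carbons and give 1-[2,4,6-trihydroxy-3,5-bis(3-methylbut-2-enyl)phenyl]propan-1-one F1. A third equivalent of the bromide with KOH in aqueous methanol at 0 °C should then alkylate one prenyl-bearing carbon with dearomatisation, and the fallback comes back to the route at the target 11.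

2. Step 1. Ionisation of the free allylic alcohol may be slow, the allyl count may drift (arrest at the aromatic diallyl stage or a fourth allylation at C4), and part of the material may rest as O-allyl ethers. Fallback: fix the allyl count covalently before the palladium step. Setting out from 1, allyl chloroformate (3.3 equiv), pyridine and catalytic DMAP in CH2Cl2 at 0 °C should give tris(prop-2-enyl) 2-propanoylbenzene-1,3,5-triyl tricarbonate F2. Pd(PPh3)4 (5 mol %) in THF at room temperature should then ionise each carbonate, expel CO2 and return the allyl group to the phenoxide (decarboxylative Tsuji–Trost allylation). O-allyl ethers would be re-ionised by zerovalent palladium until all three groups rest on carbon, so the fallback comes back to the route at 5.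

Further compounds
F1 | step 2 | 1-[2,4,6-trihydroxy-3,5-bis(3-methylbut-2-enyl)phenyl]propan-1-one | CCC(=O)c1c(O)c(CC=C(C)C)c(O)c(CC=C(C)C)c1O
F2 | step 1 | tris(prop-2-enyl) 2-propanoylbenzene-1,3,5-triyl tricarbonate | CCC(=O)c1c(OC(=O)OCC=C)cc(OC(=O)OCC=C)cc1OC(=O)OCC=C
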